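**Retrosynthetic overview**
1. Target 15 ⇐ 7-oxanorbornene 14 by rhodium-catalysed anti-SN2' opening with chloride: the bridge oxygen stays on C1 as the tertiary hydroxyl, chloride enters trans at C2, and the alkene moves to C3=C4.
2. 14 ⇐ diol 12 by benzoylation of the two hydroxyls freed from boron, then acid cleavage of the chiral auxiliary ether.
3. 12 ⇐ boronate 10 by a boron-tethered intramolecular Diels–Alder reaction of a furan and C–B oxidation; this forms C4–C5 and C1–C6 of the target in one operation. 10 ⇐ ynol ether 7 + (−)-Ipc2BH + furfural; 7 ⇐ (R)-1-(2,4,6-triisopropylphenyl)ethanol + trichloroethylene.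
4. Enabling feature: the CH2–O and C6–O oxygens flank C1 in a 1,3-relationship, so one boron atom can bridge them (furan C2–CH2–O–B–CH=, a five-membered 1,2-oxaborolane in the adduct); the C1–O/C4 pair is the ring oxygen and the two α-carbons of a furan.
5. Ring order: the furan ring is bought (furfural); the cyclohexene ring closes in step 4 together with the temporary oxa-bridge and oxaborolane; the oxaborolane is cleaved in the same step and the oxa-bridge in step 7.

Key step: step 4

Remark: the furan is assumed to add to the alkene face opposite the aryl group of the (R)-auxiliary (s-trans enol ether, carbinol C–H eclipsed with the vinyl C–H); this assignment of the absolute sense rests on that model.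

Locants for the bicyclic compounds (7-oxabicyclo[2.2.1]hept-5-ene): C1 quaternary bridgehead, C2 exo-oxygenated carbon, C3 endo-oxygenated carbon, C4 bridgehead CH, C5=C6, O7. They become C1, C6, C5, C4, C3 and C2 of the target ring, in that order.

**Route**

Step 1
Reactants: 1 (R)-1-(2,4,6-triisopropylphenyl)ethanol; 2 trichloroethylene
Product: 5 2-[(1R)-1-{[(E)-1,2-dichloroethenyl]oxy}ethyl]-1,3,5-triisopropylbenzene, via potassium alkoxide 3 (not isolated), via dichloroacetylene 4 (not isolated)
Conditions: KH, THF, 0 °C; then 2, −50 °C → rt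
Reagents that add atoms: none
Why: The alkoxide eliminates HCl from trichloroethylene to give dichloroacetylene and then adds to it anti (nucleophilic addition to a haloalkyne), which should give the E-dichloroenol ether without touching the carbinol stereocentre.

Step 2
Reactants: 5 the E-dichloroenol ether
Product: 7 2-[(1R)-1-(ethynyloxy)ethyl]-1,3,5-triisopropylbenzene, via lithium alkoxyacetylide 6 (not isolated)
Conditions: n-BuLi (2.2 equiv), THF, −78 → −40 °C; then H2O, −78 °C; kept cold and used at once
Reagents that add atoms: none
Why: Deprotonation, loss of LiCl and chlorine–lithium exchange (the dehydrohalogenation–metalation sequence established for dichloroenol ethers) should give the lithium alkoxyacetylide, which water protonates to the terminal ynol ether; no stereocentre is formed.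

Step 3
Reactants: 7 the ynol ether; 8 furfural (2.0 equiv)
Product: 10 bis(furan-2-ylmethyl) [(E)-2-{(1R)-1-(2,4,6-triisopropylphenyl)ethoxy}ethenyl]boronate (used crude), via alkenylbis(isopinocampheyl)borane 9 (not isolated)
Conditions: (−)-Ipc2BH (1.0 equiv), THF, −25 → 0 °C; then 8, 0 °C → rt; volatiles and α-pinene removed in vacuo
Reagents that add atoms: (−)-diisopinocampheylborane, [BH]([C@@H]1C[C@@H]2C[C@H]([C@H]1C)C2(C)C)[C@@H]1C[C@@H]2C[C@H]([C@H]1C)C2(C)C
Why: syn-Hydroboration of the terminal ynol ether should place boron on the unsubstituted carbon and set the E geometry, and furfural is then reduced by β-hydride transfer from each isopinocampheyl group (aldehyde-induced dealkylation of isopinocampheylboranes with loss of α-pinene), which installs both furfuryloxy groups on boron under neutral conditions.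

Step 4
Reactants: 10 the bis(furfuryl) alkenylboronate
Product: 12 (1R,2R,3R,4R)-1-(hydroxymethyl)-3-[(1R)-1-(2,4,6-triisopropylphenyl)ethoxy]-7-oxabicyclo[2.2.1]hept-5-en-2-ol (2-exo hydroxyl; 3-endo ether), via oxaborolane cycloadduct 11 (not isolated)
Conditions: CH2Cl2, 12 kbar, 40 °C; then 30% H2O2, 3 M NaOH, THF, 0 °C
Reagents that add atoms: hydrogen peroxide, OO
Why: Proposed new method: the furfuryloxy groups on trigonal boron hold a furan three atoms (C–O–B) from the vinyl carbon, and a concerted suprafacial [4+2] cycloaddition between the furan (C2 and C5 as diene termini) and the B–CH=CH–O alkene forms both ring bonds, pressure being used because this cycloaddition has a large negative activation and reaction volume and the electron-rich alkene would otherwise leave the equilibrium on the open side. The closest known reaction types are the alkenylboronate-tethered intramolecular Diels–Alder reaction of dienols followed by C–B oxidation and the intramolecular Diels–Alder reaction of furans through three-atom tethers; the new element is their combination with a 2-alkoxyvinyl boronate. Two rings close: the six-membered carbocycle by the cycloaddition itself and a five-membered 1,2-oxaborolane in the fused mode with the tether exo, the only mode a three-atom tether across a bridgehead bond allows. The tether thus fixes the regiochemistry (boron-bearing carbon to the substituted furan carbon) and puts boron exo at C2, the E alkene then places the ether oxygen endo at C3 and trans to boron, and the bridgehead centres C1 and C4 follow from suprafacial addition. The absolute sense is set by the auxiliary, whose aryl group covers one face of the s-trans enol ether and, being on the endo side, would meet the furan there, so the furan adds to the other face and the minor diastereomer can be removed by chromatography of 12. Oxidation replaces C–B by C–O with retention and frees the primary alcohol, so that exactly the two hydroxyls that must carry benzoates are unveiled; the needed selectivities are therefore tether-controlled regio- and exo-selectivity, auxiliary-controlled facial selectivity and chemoselective oxidation of boron.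

Step 5
Reactants: 12 the diol
Product: 13 [(1R,2R,3S,4R)-2-(benzoyloxy)-3-[(1R)-1-(2,4,6-triisopropylphenyl)ethoxy]-7-oxabicyclo[2.2.1]hept-5-en-1-yl]methyl benzoate
Conditions: BzCl (3 equiv), pyridine, DMAP (cat.), CH2Cl2, 0 °C → rt
Reagents that add atoms: benzoyl chloride, O=C(Cl)c1ccccc1
Why: Acylation under nucleophilic catalysis should esterify the primary and the hindered exo secondary hydroxyl, the only free hydroxyls, with no change at any stereocentre.

Step 6
Reactants: 13 the dibenzoate ether
Product: 14 [(1R,2R,3S,4R)-2-(benzoyloxy)-3-hydroxy-7-oxabicyclo[2.2.1]hept-5-en-1-yl]methyl benzoate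
Conditions: CF3CO2H, CH2Cl2, 0 °C
Reagents that add atoms: none
Why: Acidolysis of the hindered benzylic ether through the 1-arylethyl cation (SN1 cleavage of an acid-labile benzylic ether) should free the endo hydroxyl with retention at C3, because the ring C–O bond is not broken.

Step 7
Reactants: 14 the oxanorbornene alcohol
Product: 15 [(1R,2R,5S,6R)-6-(benzoyloxy)-2-chloro-1,5-dihydroxycyclohex-3-en-1-yl]methyl benzoate (target)
Conditions: [Rh(cod)Cl]2 (2.5 mol %), dppf, Fe(C5H4PPh2)2 (6 mol %), Et3N·HCl (5 equiv), THF, 60 °C
Reagents that add atoms: triethylamine hydrochloride, CC[NH+](CC)CC.[Cl-]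
Why: In this rhodium-catalysed anti-SN2' ring opening of an oxabicyclic alkene with a halide nucleophile, monovalent rhodium should add to the exo face and ionise the C4–O7 bond (the one remote from the carbon flanked by two acyloxy-bearing carbons), and chloride should then attack bicyclic C6 from the endo face, which sets the new stereocentre (C2 of the target) trans to the hydroxyl left on C1.

**Compound list**
1 | (R)-1-(2,4,6-triisopropylphenyl)ethanol | C[C@@H](O)c1c(C(C)C)cc(C(C)C)cc1C(C)C | starting material
2 | trichloroethylene | ClC=C(Cl)Cl | starting material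
3 | potassium (1R)-1-(2,4,6-triisopropylphenyl)ethoxide | C[C@@H]([O-])c1c(C(C)C)cc(C(C)C)cc1C(C)C.[K+] | intermediate
4 | dichloroacetylene | ClC#CCl | intermediate
5 | 2-[(1R)-1-{[(E)-1,2-dichloroethenyl]oxy}ethyl]-1,3,5-triisopropylbenzene | C[C@@H](O/C(Cl)=C\Cl)c1c(C(C)C)cc(C(C)C)cc1C(C)C | intermediate
6 | lithium 2-[(1R)-1-(2,4,6-triisopropylphenyl)ethoxy]ethynide | [Li]C#CO[C@H](C)c1c(C(C)C)cc(C(C)C)cc1C(C)C | intermediate
7 | 2-[(1R)-1-(ethynyloxy)ethyl]-1,3,5-triisopropylbenzene | C[C@@H](OC#C)c1c(C(C)C)cc(C(C)C)cc1C(C)C | intermediate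
8 | furfural (furan-2-carbaldehyde) | O=Cc1ccco1 | starting material
9 | [(E)-2-{(1R)-1-(2,4,6-triisopropylphenyl)ethoxy}ethenyl]bis(isopinocampheyl)borane | C[C@@H](O/C=C/B([C@@H]1C[C@@H]2C[C@H]([C@H]1C)C2(C)C)[C@@H]1C[C@@H]2C[C@H]([C@H]1C)C2(C)C)c1c(C(C)C)cc(C(C)C)cc1C(C)C | intermediate
10 | bis(furan-2-ylmethyl) [(E)-2-{(1R)-1-(2,4,6-triisopropylphenyl)ethoxy}ethenyl]boronate | C[C@@H](O/C=C/B(OCc1ccco1)OCc1ccco1)c1c(C(C)C)cc(C(C)C)cc1C(C)C | intermediate
11 | oxaborolane cycloadduct: 7-oxabicyclo[2.2.1]hept-5-ene with boron (carrying one furan-2-ylmethoxy group) bonded exo to C2 and through O–CH2 to C1, auxiliary ether endo at C3 | c1ccc(COB2OC[C@@]34C=C[C@@H](O3)[C@H](O[C@H](C)c3c(C(C)C)cc(C(C)C)cc3C(C)C)[C@@H]24)o1 | intermediate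
12 | (1R,2R,3R,4R)-1-(hydroxymethyl)-3-[(1R)-1-(2,4,6-triisopropylphenyl)ethoxy]-7-oxabicyclo[2.2.1]hept-5-en-2-ol | OC[C@@]12C=C[C@@H](O1)[C@H](O[C@H](C)c1c(C(C)C)cc(C(C)C)cc1C(C)C)[C@H]2O | intermediate
13 | [(1R,2R,3S,4R)-2-(benzoyloxy)-3-[(1R)-1-(2,4,6-triisopropylphenyl)ethoxy]-7-oxabicyclo[2.2.1]hept-5-en-1-yl]methyl benzoate | O=C(OC[C@@]12C=C[C@@H](O1)[C@H](O[C@H](C)c1c(C(C)C)cc(C(C)C)cc1C(C)C)[C@H]2OC(=O)c1ccccc1)c1ccccc1 | intermediate
14 | [(1R,2R,3S,4R)-2-(benzoyloxy)-3-hydroxy-7-oxabicyclo[2.2.1]hept-5-en-1-yl]methyl benzoate | O=C(OC[C@@]12C=C[C@@H](O1)[C@H](O)[C@H]2OC(=O)c1ccccc1)c1ccccc1 | intermediate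
15 | [(1R,2R,5S,6R)-6-(benzoyloxy)-2-chloro-1,5-dihydroxycyclohex-3-en-1-yl]methyl benzoate | O=C(OC[C@]1(O)[C@H](Cl)C=C[C@H](O)[C@H]1OC(=O)c1ccccc1)c1ccccc1 | target

Total steps: 7. Longest linear sequence: 7 steps (1 → 15; furfural 8 enters at step 3).

**Steps most likely to fail**

Step 4 (Proposed new method). The cycloaddition of an electron-rich furan to an electron-rich alkoxyvinylboronate may be too slow, or may revert on decompression before oxidation, and facial control by the auxiliary may be poor. The fallback uses known chemistry, sets out from furfural 8 and comes back at 14. Furfural is reduced (NaBH4, MeOH) to furan-2-ylmethanol F1 and benzoylated (BzCl, pyridine) to furan-2-ylmethyl benzoate F2. A thermal intermolecular Diels–Alder reaction with vinylene carbonate (neat, 120 °C, sealed tube), separation of the endo isomer and resolution of the racemate on a chiral stationary phase should give the exo cyclic carbonate F3. LiOH (aqueous THF, 0 °C) should open the strained cis-fused carbonate faster than the benzoate and give the exo,exo-diol F4. TBSCl and imidazole should silylate the less hindered 3-hydroxyl to give the silyl ether F5, and BzCl with DMAP then gives the dibenzoate silyl ether F6. HF·pyridine frees the exo alcohol F7, a Dess–Martin oxidation gives the ketone F8, and NaBH4 delivers hydride from the exo face to give the endo alcohol 14.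

Step 7. Ionisation of this non-benzo, bridgehead-substituted oxabicycle may be slow, chloride may add at the distal allyl terminus, and the allylic chloride formed may re-ionise under the catalyst with loss of configuration or aromatisation. The fallback sets out from 14 and comes back at 15, replacing transition-metal catalysis by Lewis-acid ionisation with neighbouring-group control: BCl3, CH2Cl2, −78 → −20 °C. The C4–O7 bond should ionise (C1 is deactivated by its two acyloxy-bearing neighbours), the exo benzoate at C2 can hold the bridge face of the allylic carbon C6, and chloride should then enter at C6 from the opposite face, as acyloxonium ions are opened by halide. This fallback makes no compound outside the list (entry F0).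

Step 6. The acid may open the strained allylic ether bridge or induce benzoyl migration before the hindered endo ether is cleaved. The fallback sets out from 13 and comes back at 15 by reversing the order of events. The rhodium-catalysed chloride opening of step 7 is run on 13 and should give the auxiliary-bearing chlorohydrin [(1R,2R,5S,6R)-6-(benzoyloxy)-2-chloro-1-hydroxy-5-[(1R)-1-(2,4,6-triisopropylphenyl)ethoxy]cyclohex-3-en-1-yl]methyl benzoate F9. The auxiliary is then removed last (CF3CO2H, CH2Cl2, 0 °C), when no oxa-bridge is left.

Further compounds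
F1 | step 4 | furan-2-ylmethanol | OCc1ccco1
F2 | step 4 | furan-2-ylmethyl benzoate | O=C(OCc1ccco1)c1ccccc1
F3 | step 4 | exo-2,3-cyclic carbonate of [2,3-dihydroxy-7-oxabicyclo[2.2.1]hept-5-en-1-yl]methyl benzoate (enantiomer kept after resolution) | O=C(OC[C@@]12C=C[C@@H](O1)[C@H]3OC(=O)O[C@@H]23)c1ccccc1
F4 | step 4 | [2-exo,3-exo-dihydroxy-7-oxabicyclo[2.2.1]hept-5-en-1-yl]methyl benzoate | O=C(OC[C@@]12C=C[C@@H](O1)[C@@H](O)[C@H]2O)c1ccccc1
F5 | step 4 | [3-exo-(tert-butyldimethylsilyloxy)-2-exo-hydroxy-7-oxabicyclo[2.2.1]hept-5-en-1-yl]methyl benzoate | O=C(OC[C@@]12C=C[C@@H](O1)[C@@H](O[Si](C)(C)C(C)(C)C)[C@H]2O)c1ccccc1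
F6 | step 4 | [2-exo-(benzoyloxy)-3-exo-(tert-butyldimethylsilyloxy)-7-oxabicyclo[2.2.1]hept-5-en-1-yl]methyl benzoate | O=C(OC[C@@]12C=C[C@@H](O1)[C@@H](O[Si](C)(C)C(C)(C)C)[C@H]2OC(=O)c1ccccc1)c1ccccc1
F7 | step 4 | [2-exo-(benzoyloxy)-3-exo-hydroxy-7-oxabicyclo[2.2.1]hept-5-en-1-yl]methyl benzoate | O=C(OC[C@@]12C=C[C@@H](O1)[C@@H](O)[C@H]2OC(=O)c1ccccc1)c1ccccc1
F8 | step 4 | [2-exo-(benzoyloxy)-3-oxo-7-oxabicyclo[2.2.1]hept-5-en-1-yl]methyl benzoate | O=C(OC[C@@]12C=C[C@@H](O1)C(=O)[C@H]2OC(=O)c1ccccc1)c1ccccc1
F0 | step 7 | none | none
F9 | step 6 | [(1R,2R,5S,6R)-6-(benzoyloxy)-2-chloro-1-hydroxy-5-[(1R)-1-(2,4,6-triisopropylphenyl)ethoxy]cyclohex-3-en-1-yl]methyl benzoate | O=C(OC[C@]1(O)[C@H](Cl)C=C[C@H](O[C@H](C)c2c(C(C)C)cc(C(C)C)cc2C(C)C)[C@H]1OC(=O)c1ccccc1)c1ccccc1
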